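The recipe's ratio is 3.00 equivalents of reagent to substrate, and the decision is whether to charge that or less for the time given.

| flask | substrate | reagent | remark | time |
|---|---|---|---|---|
| Friday's | 0.50 M | 1 M | run made earlier |  |
| Monday's | 0.50 M | 2.2 M | run made earlier |  |
| Wednesday's | 0.25 M | 1.5 M | run made earlier |  |
| flask | 0.50 M | 1.50 M |  | 2.5 d |

| run | time / h | single product / % |
|---|---|---|
| Friday's | 4.00 | 12.3 |
| Friday's | 6.00 | 17.4 |
| Friday's | 10.0 | 25.4 |
| Friday's | 20.0 | 40.0 |
| Friday's | 30.0 | 49.6 |
| Friday's | 50.0 | 57.8 |
| Monday's | 8.00 | 40.8 |
| Monday's | 15.0 | 54.5 |
| Monday's | 25.0 | 61.4 |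
| Monday's | 30.0 | 61.9 |
| Monday's | 40.0 | 60.7 |
| Monday's | 50.0 | 55.4 |
| Wednesday's | 4.00 | 17.1 |
| Wednesday's | 8.00 | 27.3 |
| Wednesday's | 15.0 | 37.7 |
| Wednesday's | 25.0 | 44.3 |
| Wednesday's | 50.0 | 34.4 |

(standard deviation of a reading: 0.5 percentage points)

- equivalents of reagent to substrate, everything else as given, that leave most single product at 2.5 d
- the amount of single product then, in percent of the substrate charged
- the amount of single product with the amounts as given

- a reading or a percentage of single product counts all its forms, free or not

I take as the zero of the scale the symmetric case: both additions of reagent equally fast, a selectivity factor of one, reagent held at its charge, so that each step is pseudo-first-order. Friday's first reading, 12.3 % at 4.00 h, taken as all the substrate consumed by then and scaled in proportion to reagent and time, gives this flask an estimated 2.95 lifetimes, a lifetime count being minus the logarithm of the fraction of substrate left by the first addition. In the symmetric case the fraction in single product is the lifetime count times the exponential of minus that count. That gives 15.4 % here and a top of 36.8 % at one lifetime, so the zero says to cut to 1.02 equivalents.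

But Monday's highest reading is 61.9 % at 30.0 h, which is 2.17 lifetimes, where the zero allows 24.8 %, so the reading stands well above it. My own reckoning therefore puts the flask's top at Monday's lifetime count, which means 2.20 equivalents.

The forecast differs from my figure: it gives 2.5 equiv with 61.5 %, and 60.5 % for the recipe, calling the loss “zero order in product and first order in reagent, like a saturated catalyst”.

The simulated flask gives 2.54 equiv with 62.7 %, and 61.7 % for the recipe, so the forecast holds.

    substrate + reagent → single product (k = 0.0401 M⁻¹ h⁻¹)
    reagent + single product → bis adduct (k = 0.0496 M⁻¹ h⁻¹)
    crystals ⇌ single product, rate k3*(cs3 - [single product]) while solid is left; crystals form when [single product] > cs3 (solubility = 46.0 mM, k = 3.66 h⁻¹)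
    single product ⇌ isomer of the product (K = 0.108, k = 0.0680 h⁻¹)
    substrate → decomposition product (k = 2.38 × 10⁻⁵ h⁻¹)

At 2.95 lifetimes the symmetric case stands at 15.4 %, and this flask without the ceiling on dissolved single product gives 17.8 %. That ceiling, together with the time given, is part of the reason for the 61.7 % found. While crystals last in this flask, at 52.5 % at the asked time, dissolved single product stays near 9.20 % of the charge, so bis adduct forms at about 0.00228 h⁻¹ times the reagent concentration, where the forecast's loss has the coefficient 0.0023. The neighbour flask with 0.60 M of reagent has an estimated 1.18 lifetimes and a symmetric 36.3 %, and it holds 48.8 % of single product.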